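**Retrosynthetic overview**
1. Atom labels follow geranylgeraniol numbering (C1 = CH2OH, C8 = ring CH–O, C18 = lactone C=O, C19 = CH2OAc). There is only one ring, the δ-lactone (ring A), and it is closed last.
2. Ring A ⇒ cut the acyl C18–O bond to give an acyclic (10Z)-8-hydroxy-18-ester seco-diterpene. Attack of the C8 oxygen on C18 is the ring closure presumed in the plant (C8 hydroxylation, C18 oxidation, lactonisation).
3. Seco ester ⇒ cut C8–C9 between two C10 halves, an enal (C1–C8, C19, C20) and a β,γ-unsaturated ester (C9–C18). One copper-catalysed enantioselective direct vinylogous aldol sets 8R and the Z-enoate, and the aldolate lactonises in the same flask without protecting groups.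
4. Enal ⇒ C6=C7 cross metathesis of (2Z)-3-methylhepta-2,6-dien-1-ol (prenol dianion + allyl bromide) with 2-(acetoxymethyl)acrolein (Riley oxidation of methallyl acetate). The acetate arrives with its building block, so C1–OH and C19–OAc never need to be differentiated.
5. Ester ⇒ deconjugative α-alkylation of ethyl crotonate with 5-bromo-2-methylpent-2-ene.

Assumption: (R)-DTBM-SEGPHOS is taken to direct attack to the Re face of the aldehyde of 7 (giving 8R); if the sense of induction proves opposite, the equally available (S)-ligand is used and nothing else changes.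

**Step 1**
Reactants: 1 prenol (3-methylbut-2-en-1-ol); 2 allyl bromide
Product: 4 (2Z)-3-methylhepta-2,6-dien-1-ol, via dilithiated prenol 3 (not isolated)
Conditions: n-BuLi (2.2 equiv), TMEDA (2.2 equiv), Et2O–hexane, 0 °C → rt, 20 h; then 2, −78 °C → rt; H2O
Reagents that add atoms: n-butyllithium [Li]CCCC (supplies the lithium of 3; nothing from it remains in 4)
Why: Alkoxide-directed allylic lithiation followed by dianion alkylation: the lithium alkoxide steers the second deprotonation to the cis methyl group and holds allyl-lithium 3 in the chelated Z form, and its primary terminus displaces bromide from 2, which fixes the 2Z trisubstituted alkene.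

**Step 2**
Reactants: 5 methallyl acetate (2-methylprop-2-enyl acetate)
Product: 6 2-(acetoxymethyl)acrolein (2-formylprop-2-enyl acetate)
Conditions: SeO2 (1.1 equiv), 1,4-dioxane, 80 °C, 4 h; distilled and kept over BHT
Reagents that add atoms: selenium dioxide O=[Se]=O
Why: Riley allylic oxidation: ene reaction of SeO2 at the alkene, [2,3]-sigmatropic shift and collapse of the selenium ester take the methyl group to the aldehyde level, the C–H bonds next to the acetate being inductively deactivated; no stereocentre is formed.

**Step 3**
Reactants: 4 (2Z)-3-methylhepta-2,6-dien-1-ol; 6 2-(acetoxymethyl)acrolein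
Product: 7 (2E,6Z)-2-formyl-8-hydroxy-6-methylocta-2,6-dienyl acetate
Conditions: 6 (3 equiv), second-generation Hoveyda–Grubbs catalyst RuCl2(H2IMes)(=CH-C6H4-2-OiPr) (5 mol%), 1,4-benzoquinone (10 mol%), CH2Cl2, 40 °C
Reagents that add atoms: none
Why: Cross metathesis of a terminal alkene with a 2-substituted acrolein, the reactivity pattern of methacrolein: the trisubstituted allylic-alcohol alkene of 4 is inert, ethene is lost, and the preferred enal geometry (formyl trans to the chain, so 6E with C19 cis to C5) results.

**Step 4**
Reactants: 8 ethyl crotonate; 9 5-bromo-2-methylpent-2-ene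
Product: 11 ethyl 2-ethenyl-6-methylhept-5-enoate (racemic), via lithium dienolate 10 (not isolated)
Conditions: LDA (1.1 equiv), DMPU, THF, −78 °C; then 9, −78 °C → rt
Reagents that add atoms: lithium diisopropylamide CC(C)N([Li])C(C)C (supplies the lithium of 10; nothing from it remains in 11)
Why: Deconjugative α-alkylation of an extended ester enolate: 10 reacts at its α-carbon with the primary bromide to give the β,γ-unsaturated ester, and the new C11 stereocentre is racemic and is erased in step 5.

**Step 5**
Reactants: 7 (2E,6Z)-2-formyl-8-hydroxy-6-methylocta-2,6-dienyl acetate; 11 ethyl 2-ethenyl-6-methylhept-5-enoate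
Product: 14 target lactone (2E,6Z)-8-hydroxy-6-methyl-2-[(2R)-5-(4-methylpent-3-enyl)-6-oxo-3,6-dihydro-2H-pyran-2-yl]octa-2,6-dienyl acetate, via copper dienolate 12 (not isolated), via seco hydroxy ester 13 (not isolated)
Conditions: [Cu(MeCN)4]PF6 (10 mol%), (R)-DTBM-SEGPHOS (11 mol%), 2-tert-butyl-1,1,3,3-tetramethylguanidine (10 mol%), 11 (2 equiv), THF, −40 °C, slow addition of 7; then 0 °C; pH 7 buffer
Reagents that add atoms: tetrakis(acetonitrile)copper hexafluorophosphate CC#N.CC#N.CC#N.CC#N.[Cu+].F[P-](F)(F)(F)(F)F (supplies the copper of 12; nothing from it remains in 14)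
Why: Proposed new method: soft enolisation of the doubly activated C11–H of 11 by the copper–bisphosphine/guanidine pair gives dienolate 12, whose fully substituted α-carbon leaves only C9 (γ) free to attack through a closed s-cis transition state in which the chiral bisphosphine exposes the Re face of the aldehyde of 7 (sets 8R) and places C9 cis to the ester, so the C8 oxygen of 13 attacks C18 and expels ethanol (six-membered geometry selects C8–O over C1–OH and C18 over the acetate), just as the 8-hydroxy-18-carboxy seco-diterpene is thought to close, and aldolates that cannot cyclise revert by retro-aldol; the closest known reaction types are the copper–bisphosphine-catalysed direct vinylogous aldol/lactonisation of unbranched β,γ-unsaturated esters with enals and the CuF–Tol-BINAP vinylogous Mukaiyama aldol of α-methyl silyl dienolates, both of which give 5,6-dihydropyran-2-ones directly.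

**Compound list**
1 | prenol (3-methylbut-2-en-1-ol) | CC(C)=CCO | starting material
2 | allyl bromide (3-bromoprop-1-ene) | C=CCBr | starting material
3 | dilithiated prenol (lithium (2Z)-4-lithio-3-methylbut-2-en-1-olate) | [Li]C/C(C)=C\CO[Li] | intermediate (not isolated)
4 | (2Z)-3-methylhepta-2,6-dien-1-ol | C=CCC/C(C)=C\CO | intermediate
5 | methallyl acetate (2-methylprop-2-enyl acetate) | CC(=C)COC(C)=O | starting material
6 | 2-(acetoxymethyl)acrolein (2-formylprop-2-enyl acetate) | C=C(C=O)COC(C)=O | intermediate
7 | (2E,6Z)-2-formyl-8-hydroxy-6-methylocta-2,6-dienyl acetate | CC(=O)OC/C(=C\CC/C(C)=C\CO)C=O | intermediate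
8 | ethyl crotonate (ethyl (E)-but-2-enoate) | CCOC(=O)/C=C/C | starting material
9 | 5-bromo-2-methylpent-2-ene | CC(C)=CCCBr | starting material
10 | lithium dienolate of ethyl crotonate (1-ethoxybuta-1,3-dien-1-olate, lithium salt) | CCOC(O[Li])=CC=C | intermediate (not isolated)
11 | ethyl 2-ethenyl-6-methylhept-5-enoate (racemic) | CCOC(=O)C(C=C)CCC=C(C)C | intermediate
12 | copper dienolate of 11 (bisphosphine on copper omitted) | CCOC(O[Cu])=C(CCC=C(C)C)C=C | intermediate (not isolated)
13 | seco hydroxy ester, ethyl (2Z,5R,6E,10Z)-6-(acetoxymethyl)-5,12-dihydroxy-10-methyl-2-(4-methylpent-3-enyl)dodeca-2,6,10-trienoate | CCOC(=O)/C(CCC=C(C)C)=C\C[C@@H](O)/C(COC(C)=O)=C/CC/C(C)=C\CO | intermediate (not isolated)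
14 | CNP0179839.1, (2E,6Z)-8-hydroxy-6-methyl-2-[(2R)-5-(4-methylpent-3-enyl)-6-oxo-3,6-dihydro-2H-pyran-2-yl]octa-2,6-dienyl acetate | CC(=O)OC/C(=C\CC/C(C)=C\CO)[C@H]1CC=C(CCC=C(C)C)C(=O)O1 | target

**Totals**
- Total step count: 5.
- Longest linear sequence: 3 steps (1 → 4 → 7 → 14, or 5 → 6 → 7 → 14).

**Three steps most likely to fail**

Step 5 is the riskiest. The α-branched ester 11 is less acidic than the known unbranched pronucleophiles. Compound 7 is a base-sensitive 2-(acetoxymethyl)enal that can lose acetate after γ-deprotonation or suffer SN2′ attack. The fallback replaces proton-transfer catalysis with a base-free Mukaiyama approach that uses a preformed silicon nucleophile and a masked hydroxyl. It sets out from 11 and 7.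
- Ester 11 is deprotonated with LDA and O-silylated with Me3SiCl (THF, −78 °C) to the silyl ketene acetal 1-ethoxy-2-(4-methylpent-3-enyl)-1-(trimethylsilyloxy)buta-1,3-diene F1.
- Compound 7 is capped with N,O-bis(trimethylsilyl)acetamide as (2E,6Z)-2-formyl-6-methyl-8-(trimethylsilyloxy)octa-2,6-dienyl acetate F2.
- F1 (1.5 equiv) and F2 are combined with Cu(OTf)2, enantiopure Tol-BINAP and Bu4N[Ph3SiF2] (10 mol% each; the copper salt is reduced in the flask to monovalent copper) in THF at −78 °C.
- Fluoride-triggered silicon-to-copper exchange gives the ligated copper dienolate without free base. The aldolate lactonises and the released copper ethoxide is silylated by F1, which gives the O-trimethylsilyl ether of the target F3.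
- Citric acid in MeOH removes the silyl group, and the fallback comes back to the route at 14.

Step 3 comes next. Compound 6 is bulkier and more electron-poor than methacrolein and polymerises easily, so conversion may stall. The fallback attaches C19 by cross-coupling instead of carrying it in with the metathesis partner. It sets out from 4.
- Cross metathesis of 4 with crotonaldehyde (same ruthenium catalyst, CH2Cl2, 40 °C) gives (2E,6Z)-8-hydroxy-6-methylocta-2,6-dienal F4.
- Amine-mediated addition–elimination α-iodination (I2, DMAP, pyridine–CH2Cl2) gives (2Z,6Z)-8-hydroxy-2-iodo-6-methylocta-2,6-dienal F5.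
- Stille coupling of F5 with (tributylstannyl)methyl acetate F6 (made from commercial (tributylstannyl)methanol with Ac2O and pyridine), using Pd2(dba)3, AsPh3 and CuI in DMF, proceeds with retention of alkene geometry and comes back to the route at 7.

Step 2 is third. Over-oxidation, loss of the acetate and polymerisation of the volatile enal can erode the yield. The fallback replaces direct C–H oxygenation by halogenation followed by N-oxide oxidation. It sets out from 5.
- Ene-type chlorination with HOCl (Ca(OCl)2, CO2, CH2Cl2–H2O) gives 2-(chloromethyl)prop-2-enyl acetate F7.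
- N-methylmorpholine N-oxide in MeCN displaces the chloride through oxygen, and the adduct collapses to the aldehyde. The fallback comes back to the route at 6.

**Further compounds**
F1 | step 5 | 1-ethoxy-2-(4-methylpent-3-enyl)-1-(trimethylsilyloxy)buta-1,3-diene | CCOC(O[Si](C)(C)C)=C(CCC=C(C)C)C=C
F2 | step 5 | (2E,6Z)-2-formyl-6-methyl-8-(trimethylsilyloxy)octa-2,6-dienyl acetate | CC(=O)OC/C(=C\CC/C(C)=C\CO[Si](C)(C)C)C=O
F3 | step 5 | O-trimethylsilyl ether of the target | CC(=O)OC/C(=C\CC/C(C)=C\CO[Si](C)(C)C)[C@H]1CC=C(CCC=C(C)C)C(=O)O1
F4 | step 3 | (2E,6Z)-8-hydroxy-6-methylocta-2,6-dienal | O=C/C=C/CC/C(C)=C\CO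
F5 | step 3 | (2Z,6Z)-8-hydroxy-2-iodo-6-methylocta-2,6-dienal | O=C/C(I)=C/CC/C(C)=C\CO
F6 | step 3 | (tributylstannyl)methyl acetate | CCCC[Sn](CCCC)(CCCC)COC(C)=O
F7 | step 2 | 2-(chloromethyl)prop-2-enyl acetate | C=C(CCl)COC(C)=O
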